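**Retrosynthetic overview**
1. The target comes from its hydroquinone by O-sulfation in the last step. The hydroquinone is carried as an electron-poor bis-tosylate.
2. The bis-tosylate comes from a bridged di-tertiary ether. One Lewis-acid ionisation breaks both C–O bonds. The C11' cation closes western ring A and then ring B, followed by 1,2-H, 1,2-Me and 1,2-H shifts. The eastern C10 cation gives the Δ1(10) alkene.
3. The bridged ether comes from a western allylic bromide and an eastern alkyl Grignard reagent (C8'–C9' bond). This bond is made while the western half is still acyclic, so no neopentyl coupling is needed.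
4. The eastern bromo ether comes from geranyllinalool. An enantioselective proton-initiated bicyclisation closes eastern ring A and then ring B with OH capture. A 1,2-H/1,2-Me shift and re-capture at C10 follow.
5. The western bromide comes from bromohydroquinone and (R)-β-citronellene, which supplies the C3' stereocentre.

**Assumption:** the presumed biosynthesis is two separate cation–olefin bicyclisations of a hexaprenyl hydroquinone, started at C23' and at C11' and each followed by 1,2-shifts. The target is made as the free bis(hydrogen sulfate) that the SMILES shows.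

**Locants:** chain atoms are C1'–C23', counted from the arene. Decalin atoms use labdane/halimane numbers with the prefix W or E.
- Western: W4 = C11', W5 = C6', W10 = C7', W9 = C2', W8 = C3'.
- Eastern: E4 = C23', E5 = C18', E10 = C19', E9 = C14', E8 = C15'.
- α and β refer to the usual labdane drawing.

**Step 1**
Reactants: 1 bromohydroquinone
Product: 2 2-bromo-1,4-phenylene bis(4-methylbenzenesulfonate)
Conditions: TsCl (2.3 equiv), Et3N, DMAP (cat.), CH2Cl2, 0 °C → rt
Reagents that add atoms: 4-toluenesulfonyl chloride Cc1ccc(cc1)S(=O)(=O)Cl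
Why: O-sulfonylation of both phenols protects the hydroquinone and makes the arene an acceptor, which step 9 needs; no stereocentre is formed.

**Step 2**
Reactants: 2 2-bromo-1,4-phenylene bis(4-methylbenzenesulfonate); 3 (R)-β-citronellene [(3R)-3,7-dimethylocta-1,6-diene]
Product: 4 2-[(1E,3R)-3,7-dimethylocta-1,6-dien-1-yl]-1,4-phenylene bis(4-methylbenzenesulfonate)
Conditions: Pd(OAc)2 (5 mol %), P(o-tol)3 (12 mol %), Et3N, DMF, 90 °C
Reagents that add atoms: none
Why: In this Mizoroki–Heck reaction aryl-Pd adds only to the terminal CH2 of the monosubstituted alkene, β-hydride loss on the benzylic side gives the conjugated E-styrene, and C3' (later W8) is carried over unchanged from 3.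

**Step 3**
Reactants: 4 2-[(1E,3R)-3,7-dimethylocta-1,6-dien-1-yl]-1,4-phenylene bis(4-methylbenzenesulfonate)
Product: 5 2-[(1E,3R,6E)-8-hydroxy-3,7-dimethylocta-1,6-dien-1-yl]-1,4-phenylene bis(4-methylbenzenesulfonate)
Conditions: SeO2 (20 mol %), t-BuOOH, salicylic acid (10 mol %), CH2Cl2, rt
Reagents that add atoms: tert-butyl hydroperoxide CC(C)(C)OO
Why: The SeO2-catalysed allylic oxidation (ene reaction, then [2,3]-shift) attacks the electron-rich isopropylidene group, not the acceptor styrene, and hydroxylates the E-methyl group, which fixes the 6'E geometry.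

**Step 4**
Reactants: 5 2-[(1E,3R,6E)-8-hydroxy-3,7-dimethylocta-1,6-dien-1-yl]-1,4-phenylene bis(4-methylbenzenesulfonate)
Product: 6 2-[(1E,3R,6E)-8-bromo-3,7-dimethylocta-1,6-dien-1-yl]-1,4-phenylene bis(4-methylbenzenesulfonate)
Conditions: CBr4, PPh3, CH2Cl2, −20 °C
Reagents that add atoms: carbon tetrabromide BrC(Br)(Br)Br
Why: The Appel reaction replaces the primary allylic OH by SN2 under neutral conditions, without allylic shift or E/Z loss.

**Step 5**
Reactants: 7 (6E,10E)-geranyllinalool (racemic)
Product: 9 (6E,10E)-3,7,11,15-tetramethylhexadeca-6,10,14-triene-1,3-diol, via B-alkyl-9-BBN adduct 8 (not isolated)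
Conditions: 9-BBN, THF, 0 °C → rt; then NaOH, H2O2, 0 °C
Reagents that add atoms: hydrogen peroxide OO
Why: In this Brown hydroboration–oxidation 9-BBN takes only the monosubstituted alkene, anti-Markovnikov, and leaves the three trisubstituted alkenes; the C11' carbinol stays racemic, which does not matter because it becomes planar in step 9.

**Step 6**
Reactants: 9 (6E,10E)-3,7,11,15-tetramethylhexadeca-6,10,14-triene-1,3-diol
Product: 11 (5β-H)-10α,13-epoxyhaliman-15-ol (8β-Me, 9β-Me, both C13 epimers), via 8α,13-epoxylabdan-15-ol 10 (not isolated)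
Conditions: confined chiral imidodiphosphorimidate Brønsted acid (3 mol %, the enantiomer that gives the (−)-ambrox series), (CF3)3COH, −20 °C; then TfOH (10 mol %), CH2Cl2–HFIP, −20 °C → rt
Reagents that add atoms: none
Why: Proposed new method: the confined acid protonates only the terminal C22'=C23' alkene and folds the triene chair–chair, so anti addition across the two E-alkenes and capture by the tertiary OH set E5 (Hα), E10 (Meβ), E9 (Hα) and E8 (Oα) in 10 (closest known type: catalytic asymmetric proton-initiated polyene cyclisation of homofarnesol to ambrox); TfOH then re-ionises the strained E8–O bond, H-9α moves to E8 and Me-10β to E9 suprafacially (fixing 8β-Me and 9β-Me), and the E10 cation, which exchanges with the Δ5(10) alkene, is re-captured by the same oxygen under thermodynamic control as the trans-fused ether with H-5β, the only isomer in which C4, C13' and the 8-methyl are all equatorial on ring B and both Me/Me 1,3-diaxial contacts of 10 are gone (closest known types: Lewis-acid 1,2-H/1,2-Me shift of drimanes and acid cycloetherification at C10 as in aureol).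

**Step 7**
Reactants: 11 (5β-H)-10α,13-epoxyhaliman-15-ol
Product: 12 (5β-H)-15-bromo-10α,13-epoxyhalimane
Conditions: CBr4, PPh3, 2,6-lutidine, CH2Cl2, 0 °C
Reagents that add atoms: carbon tetrabromide BrC(Br)(Br)Br
Why: The buffered Appel reaction converts the primary alcohol by SN2 and leaves the acid-labile di-tertiary ether and all stereocentres untouched.

**Step 8**
Reactants: 12 (5β-H)-15-bromo-10α,13-epoxyhalimane; 6 2-[(1E,3R,6E)-8-bromo-3,7-dimethylocta-1,6-dien-1-yl]-1,4-phenylene bis(4-methylbenzenesulfonate)
Product: 14 bridged ether with the full C30 chain (western (1'E,3'R,6'E)-dienyl arene joined through C8'–C9' to the eastern epoxyhalimane), via alkylmagnesium bromide 13 (not isolated)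
Conditions: Mg, THF, 40 °C; then 6, Li2CuCl4 (3 mol %), THF, −40 → 0 °C
Reagents that add atoms: none
Why: The copper-catalysed Grignard–allyl bromide coupling (Kochi–Schlosser type) goes SN2 at the unhindered CH2Br with retention of the 6'E alkene, and aryl tosylates are inert to RMgBr/Cu at this temperature; no stereocentre is touched.

**Step 9**
Reactants: 14 bridged ether with the full C30 chain
Product: 16 bis(4-methylbenzenesulfonate) of the target's hydroquinone, via dormant ring-fusion dichloride 15 (not isolated)
Conditions: TiCl4 (4 equiv), 2,6-di-tert-butyl-4-methylpyridine (0.5 equiv, proton trap), CH2Cl2, −78 °C, 20 min; then 1,2,2,6,6-pentamethylpiperidine (8 equiv), −78 → −40 °C; aq NaHCO3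
Reagents that add atoms: none
Why: Proposed new method: TiCl4 makes the bridging oxygen the leaving group for both tertiary carbons; the planar C11' cation (so both C11' epimers converge) is attacked by C6', and C7' by the styrene carbon C2', in one chair–chair fold fixed by the (R)-C3' methyl and the bulky eastern arm both lying equatorial, which sets W4, W5 and W10; the poor benzylic cation beside the bis-sulfonylated arene is drained by 1,2-H (W9→C1'), 1,2-Me (W10β→W9β) and 1,2-H (W5α→W10α) shifts that move the charge away from the acceptor arene to W5 and fix W9 and W10; both ring-fusion cations rest as tertiary chlorides with no free proton present, and the hindered amine then removes the exposed CH2 hydrogens (W6-H, E1-H) rather than the buried tertiary W10-H and E5-H, which gives the two trisubstituted alkenes and leaves E5, E8 and E9 untouched (closest known types: Stork–Eschenmoser cation–olefin bicyclisation steered by a stereocentre in the chain, friedo 1,2-shift cascades, and hindered-base end-quenching of quasi-living tertiary carbocations to the less substituted alkene).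

**Step 10**
Reactants: 16 bis(4-methylbenzenesulfonate) of the target's hydroquinone
Product: 17 hydroquinone of the target (free 1,4-diol)
Conditions: KOH (10 equiv), MeOH–THF, 60 °C, argon; aq NH4Cl, Na2S2O4 wash
Reagents that add atoms: none
Why: Alkaline hydrolysis of the aryl sulfonates (attack at sulfur) frees both phenols, and the base leaves the acid-sensitive alkenes and all stereocentres alone.

**Step 11**
Reactants: 17 hydroquinone of the target
Product: 19 target, via bis(pyridinium) disulfate salt 18 (not isolated)
Conditions: SO3·pyridine (6 equiv), pyridine, rt; then strong-acid cation-exchange resin (H+ form), MeOH–H2O, 0 °C, freeze-dry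
Reagents that add atoms: sulfur trioxide–pyridine complex [O-]S(=O)(=O)[n+]1ccccc1
Why: O-sulfation of both phenols with a buffered SO3 donor, followed by cold ion exchange, gives the free bis(hydrogen sulfate) without alkene migration; no stereocentre is affected.

**Compound list**
1 | bromohydroquinone | Oc1ccc(O)c(Br)c1 | starting material
2 | 2-bromo-1,4-phenylene bis(4-methylbenzenesulfonate) | Cc1ccc(cc1)S(=O)(=O)Oc1ccc(OS(=O)(=O)c2ccc(C)cc2)c(Br)c1 | intermediate
3 | (R)-β-citronellene | C=C[C@H](C)CCC=C(C)C | starting material
4 | (1'E,3'R)-styrene ditosylate | Cc1ccc(cc1)S(=O)(=O)Oc1ccc(OS(=O)(=O)c2ccc(C)cc2)c(/C=C/[C@H](C)CCC=C(C)C)c1 | intermediate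
5 | (1'E,3'R,6'E)-8'-allylic alcohol | Cc1ccc(cc1)S(=O)(=O)Oc1ccc(OS(=O)(=O)c2ccc(C)cc2)c(/C=C/[C@H](C)CC/C=C(\C)CO)c1 | intermediate
6 | (1'E,3'R,6'E)-8'-allylic bromide | Cc1ccc(cc1)S(=O)(=O)Oc1ccc(OS(=O)(=O)c2ccc(C)cc2)c(/C=C/[C@H](C)CC/C=C(\C)CBr)c1 | intermediate
7 | (6E,10E)-geranyllinalool (racemic) | C=CC(C)(O)CC/C=C(\C)CC/C=C(\C)CCC=C(C)C | starting material
8 | B-alkyl-9-BBN adduct of 7 | CC(O)(CCB1C2CCCC1CCC2)CC/C=C(\C)CC/C=C(\C)CCC=C(C)C | intermediate
9 | (6E,10E)-3,7,11,15-tetramethylhexadeca-6,10,14-triene-1,3-diol | OCCC(C)(O)CC/C=C(\C)CC/C=C(\C)CCC=C(C)C | intermediate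
10 | 8α,13-epoxylabdan-15-ol (5α-H, 9α-H, 10β-Me; C13 epimers) | OCCC1(C)CC[C@@H]2[C@@]3(C)CCCC(C)(C)[C@@H]3CC[C@@]2(C)O1 | intermediate
11 | (5β-H)-10α,13-epoxyhaliman-15-ol (8β-Me, 9β-Me; C13 epimers) | OCCC1(C)CC[C@]2(C)[C@@H](C)CC[C@@H]3C(C)(C)CCC[C@@]23O1 | intermediate
12 | (5β-H)-15-bromo-10α,13-epoxyhalimane | BrCCC1(C)CC[C@]2(C)[C@@H](C)CC[C@@H]3C(C)(C)CCC[C@@]23O1 | intermediate
13 | Grignard reagent of 12 | Br[Mg]CCC1(C)CC[C@]2(C)[C@@H](C)CC[C@@H]3C(C)(C)CCC[C@@]23O1 | intermediate
14 | bridged ether with the full C30 chain | Cc1ccc(cc1)S(=O)(=O)Oc1ccc(OS(=O)(=O)c2ccc(C)cc2)c(/C=C/[C@H](C)CC/C=C(\C)CCCC2(C)CC[C@]3(C)[C@@H](C)CC[C@@H]4C(C)(C)CCC[C@@]34O2)c1 | intermediate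
15 | ring-fusion dichloride (W5-Cl, E10-Cl; C–Cl configuration not defined) | C[C@@H]1CCC2(Cl)[C@@H](CCC[C@@]2(C)CC[C@@]2(C)C3(Cl)CCCC(C)(C)[C@H]3CC[C@@H]2C)[C@]1(C)Cc1cc(OS(=O)(=O)c2ccc(C)cc2)ccc1OS(=O)(=O)c1ccc(C)cc1 | intermediate
16 | ditosylate of the target's hydroquinone | C[C@@H]1CC=C2[C@@H](CCC[C@@]2(C)CC[C@@]2(C)C3=CCCC(C)(C)[C@H]3CC[C@@H]2C)[C@]1(C)Cc1cc(OS(=O)(=O)c2ccc(C)cc2)ccc1OS(=O)(=O)c1ccc(C)cc1 | intermediate
17 | hydroquinone of the target | C[C@@H]1CC=C2[C@@H](CCC[C@@]2(C)CC[C@@]2(C)C3=CCCC(C)(C)[C@H]3CC[C@@H]2C)[C@]1(C)Cc1cc(O)ccc1O | intermediate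
18 | bis(pyridinium) salt of the target | C[C@@H]1CC=C2[C@@H](CCC[C@@]2(C)CC[C@@]2(C)C3=CCCC(C)(C)[C@H]3CC[C@@H]2C)[C@]1(C)Cc1cc(OS(=O)(=O)[O-])ccc1OS(=O)(=O)[O-].c1cc[nH+]cc1.c1cc[nH+]cc1 | intermediate
19 | target | C[C@@H]1CC=C2[C@@H](CCC[C@@]2(C)CC[C@@]2(C)C3=CCCC(C)(C)[C@H]3CC[C@@H]2C)[C@]1(C)Cc1cc(OS(=O)(=O)O)ccc1OS(=O)(=O)O | target

**Total step count:** 11.
**Longest linear sequence:** 8 (steps 1–4 and 8–11). Steps 5–7 form the second branch.

**Steps most likely to fail**

**Step 9.**
- The acceptor styrene may capture the C7' cation too slowly.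
- W4 selectivity rests only on the equatorial preference of the eastern arm.
- The C11' cation could attack E1 of an eastern alkene that forms early.
- The tetrasubstituted Δ5(10) isomers are the thermodynamic sinks in both halves.

The fallback sets out from 14 and comes back at 16. The ionisation is run with the pentamethylpiperidine present from the start, so both cations are simply deprotonated at their least hindered positions. This gives the ring-opened pentaene F1, with the eastern Δ1(10) decalin complete and C11' as a 1,1-disubstituted alkene. The western bicyclisation is then started from F1 by cobalt–salen hydrogen-atom transfer with radical–polar crossover (PhSiH3, N-fluoro-2,4,6-collidinium triflate). This touches only the 1,1-disubstituted alkene. It runs without acid and with collidine as the terminating base.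

**Step 6.**
- The enantioselective closure has not been tested with a tertiary OH terminator.
- The di-tertiary ether can lose water.
- The spiro ether at E9 or the cis-fused (H-5α) ether may compete with 11.

The fallback sets out from 9 and comes back at 11. Diol 9 is cyclised with a squalene–hopene cyclase variant (whole cells), and 10 is isolated. BF3·OEt2 at low temperature then takes 10 to the known end point of the 1,2-H/1,2-Me shift, halim-5(10)-ene-13,15-diol F2. In a separate operation F2 is closed to 11 by acid cycloetherification run to equilibrium. Any cis-fused ether is recycled through F2.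

**Step 2.** β-Hydride loss toward C3' would give the allylbenzene isomer and erase the only purchased stereocentre. The fallback sets out from 3 (with 2) and comes back at 4. Compound 3 is converted by Pd-catalysed boryl-Heck reaction (catBCl, then pinacol) into the (E)-alkenyl pinacol boronate F3. F3 is joined to 2 by Suzuki–Miyaura coupling (Pd(dppf)Cl2, K3PO4, THF–H2O). The aryl–vinyl bond then forms by reductive elimination, with no β-hydride step next to C3'.

**Further compounds**
F1 | step 9 | ring-opened pentaene (C11' methylidene, eastern halim-1(10)-ene unit, western (1'E,3'R,6'E)-dienyl arene ditosylate) | Cc1ccc(cc1)S(=O)(=O)Oc1ccc(OS(=O)(=O)c2ccc(C)cc2)c(/C=C/[C@H](C)CC/C=C(\C)CCCC(=C)CC[C@@]2(C)C3=CCCC(C)(C)[C@H]3CC[C@@H]2C)c1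
F2 | step 6 | halim-5(10)-ene-13,15-diol (8β-Me, 9β-Me; C13 epimers) | OCCC(C)(O)CC[C@]1(C)[C@@H](C)CCC2=C1CCCC2(C)C
F3 | step 2 | 2-[(1E,3R)-3,7-dimethylocta-1,6-dien-1-yl]-4,4,5,5-tetramethyl-1,3,2-dioxaborolane | CC(C)=CCC[C@@H](C)/C=C/B1OC(C)(C)C(C)(C)O1
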